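(The constants are made up; no experiment stands behind them.)

At late times this flask can end in one of two ways: at the equilibrium of the reversible step, or wherever the free catalyst dies.

starting material 0.050 M; partner 1.20 equiv; second substrate 1.00 equiv; precatalyst 13 mol%; time 3.0 h

    starting material + partner + free catalyst ⇌ free catalyst + target (K1 = 48.3 /M, k1 = 2.81 /M²/s)
    precatalyst → free catalyst (k2 = 0.0368 /s)
    free catalyst → spent catalyst (k3 = 7.84 × 10⁻⁴ /s)
    second substrate + partner + free catalyst → free catalyst + second product (k4 = 1.12 /M²/s)

* conversion of starting material at 3.0 h
* amount of target at 3.0 h, in percent of the starting material charged

Starting material leaves by the reversible step and by no other, so conversion and target yield are the same number. Now the ladder of times. The precatalyst has a half-life of 0.31 min, shorter than the free catalyst's 14.7 min, so I count the loading as free catalyst from the start. At the opening, with partner and catalyst held at their starting values (pseudo-first-order), starting material halves in 10.5 min, only a little faster than the catalyst dies. The time allowed is ten times the catalyst's half-life, so the clock matters less than what the catalyst can do before it dies. I call this the catalyst budget: the forward rate constant times starting partner times catalyst loading, divided by the decay constant, which counts the e-foldings of starting material the catalyst can pay for.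

budget = 1.40

equilibrium ratio of target to starting material at full partner = 2.9

Partner also feeds the second substrate, so I guess a mean of 0.800 equivalents, which scales the ratio and the budget alike:

ratio = 1.93

fraction converted = 49.9 %

The forecast says 43 % for conversion and 43 % for target, each within 40 % to 46 %, and it reckons that “the catalyst has fully died by 3 h”. My figure is higher.

This flask gives 44.6 % conversion and 44.6 % target. At 3.00 h its free catalyst stands at 0.0215 % of the catalyst charged, the relaxation half-life of the reversible step, both ways together, is 28.4 d, longer than the 3.0 h allowed, and the ratio of target to starting material is 0.806 against 1.14 at equilibrium with the partner present. The budget goes with the square of the charge at a fixed recipe, so the neighbour at 0.020 M has 0.224, which at full partner and with no back reaction pays for 20.1 %, and that neighbour converts 16.4 %.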